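**Retrosynthetic overview**

1. The last disconnections are the C3 caffeate ester (Steglich coupling) and the protecting groups: aryl silyl ethers fall to fluoride, benzyl ethers to BCl3/pentamethylbenzene, which spares the cinnamate alkene.
2. Ring C is opened at O1–C2: a Mitsunobu closure with inversion at C2 of an anti (2S,3R) chain whose C3 oxygen is a MOM ether gives the 2,3-cis (2R,3R) flavan.
3. The plan rests on ring A: a phloroglucinol alkylated at C4a, whose oxygen at C8a must become O1 while those at C5 and C7 end as free phenols. It is built from open-chain carbons by benzannulation of 3-(benzyloxy)cyclobutenone (C6, C7, C8, C8a) with a siloxyalkyne (C4a, C5) that already carries C2–C4; this gives C8a–OH free, C5–OSi and C7–OBn.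
4. The siloxyalkyne comes from the ring B aldehyde: vinyl addition, Sharpless epoxidation as a kinetic resolution (sets C2 and C3), acetylide opening of the epoxide, and oxidation of the lithium acetylide to the ynolate.
5. Ring order: ring B (from 3,4,5-trihydroxybenzaldehyde), then ring A (benzannulation), then ring C (Mitsunobu).

Key step: step 10

Remark: reagent adducts that exist only within a mechanism (alkoxyphosphonium, O-acylisourea, titanium alkoxides) are not numbered; lithiated and pericyclic intermediates that persist in the flask are.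

**Route**

Step 1
Reactants: 1 3,4,5-trihydroxybenzaldehyde
Product: 2 3,4,5-tris(benzyloxy)benzaldehyde
Conditions: BnBr, K2CO3, DMF, rt to 60 °C, N2
Reagents that add atoms: benzyl bromide BrCc1ccccc1
Why: Williamson etherification of the three phenols under carbonate base leaves the aldehyde untouched.

Step 2
Reactants: 2 3,4,5-tris(benzyloxy)benzaldehyde
Product: 3 racemic 1-[3,4,5-tris(benzyloxy)phenyl]prop-2-en-1-ol
Conditions: CH2=CHMgBr, THF, −78 to 0 °C; aq NH4Cl
Reagents that add atoms: vinylmagnesium bromide C=C[Mg]Br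
Why: Grignard 1,2-addition to the aryl aldehyde gives the racemic secondary allylic alcohol needed for the resolution.

Step 3
Reactants: 3 racemic 1-[3,4,5-tris(benzyloxy)phenyl]prop-2-en-1-ol
Product: 4 (S)-[(R)-oxiran-2-yl][3,4,5-tris(benzyloxy)phenyl]methanol (erythro epoxy alcohol)
Conditions: Ti(OiPr)4 (cat.), L-(+)-diisopropyl tartrate (cat.), t-BuOOH (0.45 equiv), 4 Å molecular sieves, CH2Cl2, −20 °C
Reagents that add atoms: tert-butyl hydroperoxide CC(C)(C)OO
Why: Sharpless asymmetric epoxidation run as a kinetic resolution: with the L-(+)-tartrate the (R)-carbinol should be the fast enantiomer and be epoxidised on the face that gives the erythro product, so the catalyst selects the carbinol centre (future C2, S) and sets the epoxide carbon (future C3, R); the (S)-enantiomer of 3 stays behind and is separated.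

Step 4
Reactants: 4 (S)-[(R)-oxiran-2-yl][3,4,5-tris(benzyloxy)phenyl]methanol
Product: 5 triethyl{(S)-[(R)-oxiran-2-yl][3,4,5-tris(benzyloxy)phenyl]methoxy}silane
Conditions: Et3SiCl, imidazole, DMF, 0 °C to rt
Reagents that add atoms: chlorotriethylsilane CC[Si](Cl)(CC)CC
Why: Standard silylation of the secondary alcohol gives an ether that tolerates organolithiums and can later be removed in the presence of an aryl silyl ether.

Step 5
Reactants: 5 triethyl{(S)-[(R)-oxiran-2-yl][3,4,5-tris(benzyloxy)phenyl]methoxy}silane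
Product: 6 (1S,2R)-1-(triethylsilyloxy)-1-[3,4,5-tris(benzyloxy)phenyl]-5-(trimethylsilyl)pent-4-yn-2-ol
Conditions: Me3SiC≡CH, n-BuLi, THF, −78 °C; BF3·OEt2; then 5, −78 °C
Reagents that add atoms: trimethylsilylacetylene (as its lithium acetylide) C#C[Si](C)(C)C
Why: BF3-promoted SN2 opening of the terminal epoxide by the lithium acetylide at the unsubstituted carbon leaves both stereocentres untouched, and the low temperature with the boron-bound alkoxide should suppress silyl migration.

Step 6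
Reactants: 6 (1S,2R)-1-(triethylsilyloxy)-1-[3,4,5-tris(benzyloxy)phenyl]-5-(trimethylsilyl)pent-4-yn-2-ol
Product: 7 (1S,2R)-2-(methoxymethoxy)-1-(triethylsilyloxy)-1-[3,4,5-tris(benzyloxy)phenyl]-5-(trimethylsilyl)pent-4-yne
Conditions: MeOCH2Cl, i-Pr2NEt, n-Bu4NI (cat.), CH2Cl2, 0 °C to rt
Reagents that add atoms: chloromethyl methyl ether COCCl
Why: Acetal protection of the C3 hydroxyl under amine base gives a group that is stable to strong base and heat and is orthogonal to the triethylsilyl ether.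

Step 7
Reactants: 7 (1S,2R)-2-(methoxymethoxy)-1-(triethylsilyloxy)-1-[3,4,5-tris(benzyloxy)phenyl]-5-(trimethylsilyl)pent-4-yne
Product: 8 (1S,2R)-2-(methoxymethoxy)-1-(triethylsilyloxy)-1-[3,4,5-tris(benzyloxy)phenyl]pent-4-yne
Conditions: K2CO3 (cat.), MeOH, 0 °C to rt
Reagents that add atoms: none
Why: Methanolysis of the alkynyl C–Si bond is fast under catalytic carbonate, while the secondary alkyl silyl ether and the acetal are stable.

Step 8
Reactants: 8 (1S,2R)-2-(methoxymethoxy)-1-(triethylsilyloxy)-1-[3,4,5-tris(benzyloxy)phenyl]pent-4-yne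
Product: 11 triisopropyl{[(4R,5S)-4-(methoxymethoxy)-5-(triethylsilyloxy)-5-[3,4,5-tris(benzyloxy)phenyl]pent-1-yn-1-yl]oxy}silane, via lithium acetylide 9 (not isolated), via lithium ynolate 10 (not isolated)
Conditions: n-BuLi, THF, −78 °C; t-BuOOLi (from t-BuOOH and LiN(SiMe3)2), −78 to 0 °C; i-Pr3SiOTf, −78 °C
Reagents that add atoms: tert-butyl hydroperoxide (as its lithium salt) CC(C)(C)OO; triisopropylsilyl trifluoromethanesulfonate CC(C)[Si](OS(=O)(=O)C(F)(F)F)(C(C)C)C(C)C
Why: Oxidation of a lithium acetylide by lithium tert-butyl peroxide gives the lithium ynolate, and the bulky silyl triflate traps it on oxygen to give the siloxyalkyne; the ethers in the chain are inert to these reagents.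

Step 9
Reactants: 12 3-ethoxycyclobut-2-en-1-one
Product: 13 3-(benzyloxy)cyclobut-2-en-1-one
Conditions: BnOH (3 equiv), camphorsulfonic acid (cat.), toluene, 40 °C, 150 mbar (EtOH removed); excess BnOH removed before use
Reagents that add atoms: benzyl alcohol OCc1ccccc1
Why: Acid-catalysed alkoxy exchange of a vinylogous ester (addition of the alcohol at C3 of the O-protonated enone, then loss of ethanol) is driven by removal of ethanol.

Step 10
Reactants: 11 triisopropyl{[(4R,5S)-4-(methoxymethoxy)-5-(triethylsilyloxy)-5-[3,4,5-tris(benzyloxy)phenyl]pent-1-yn-1-yl]oxy}silane; 13 3-(benzyloxy)cyclobut-2-en-1-one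
Product: 18 5-(benzyloxy)-2-{(2R,3S)-2-(methoxymethoxy)-3-(triethylsilyloxy)-3-[3,4,5-tris(benzyloxy)phenyl]propyl}-3-(triisopropylsilyloxy)phenol, via vinylketene 14 (not isolated), via vinylcyclobutenone 15 (not isolated), via dienylketene 16 (not isolated), via cyclohexadienone 17 (not isolated)
Conditions: 13 (1.5 equiv, two portions), toluene, 80 °C then 110 °C, sealed tube, Ar
Reagents that add atoms: none
Why: Heating opens 13 in a four-electron electrocyclic reaction to the (benzyloxy)vinylketene 14, whose ketene carbon is attacked by the nucleophilic chain-bearing carbon of ynol ether 11 in a [2+2] cycloaddition (new bonds C4a–C8a and C5–C6) to give 15; 15 reopens to dienylketene 16, which closes C8–C8a to dienone 17 and tautomerises to the phenol. The closest known reaction type is the Danheiser benzannulation of cyclobutenones with trialkylsiloxyalkynes to resorcinol monosilyl ethers; the 3-alkoxy group is a spectator that ends as the C7 benzyl ether. Ring A is closed by a thermal six-electron electrocyclisation of the acyclic dienylketene followed by enolisation. No stereocentre is created: C2 and C3 of the chain only have to survive neutral heating, and the transient sp3 carbon of 15 is erased on ring opening. The selectivity needed is the orientation of the [2+2] step, which the polarity of the partners fixes (electrophilic ketene carbon, nucleophilic β-carbon of the siloxyalkyne), so the free hydroxyl can appear only at C8a, the silyl ether at C5 and the benzyl ether at C7. Excess cyclobutenone added in portions keeps the vinylketene concentration low so that the new phenol is not acylated.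

Step 11
Reactants: 18 5-(benzyloxy)-2-{(2R,3S)-2-(methoxymethoxy)-3-(triethylsilyloxy)-3-[3,4,5-tris(benzyloxy)phenyl]propyl}-3-(triisopropylsilyloxy)phenol
Product: 19 5-(benzyloxy)-2-{(2R,3S)-3-hydroxy-2-(methoxymethoxy)-3-[3,4,5-tris(benzyloxy)phenyl]propyl}-3-(triisopropylsilyloxy)phenol
Conditions: AcOH/THF/H2O (3:1:1), rt
Reagents that add atoms: none
Why: Mild aqueous acid hydrolyses the secondary triethylsilyl ether, while the aryl triisopropylsilyl ether, the acetal and the benzyl ethers are stable.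

Step 12
Reactants: 19 5-(benzyloxy)-2-{(2R,3S)-3-hydroxy-2-(methoxymethoxy)-3-[3,4,5-tris(benzyloxy)phenyl]propyl}-3-(triisopropylsilyloxy)phenol
Product: 20 (2R,3R)-7-(benzyloxy)-3-(methoxymethoxy)-2-[3,4,5-tris(benzyloxy)phenyl]-5-(triisopropylsilyloxy)chromane
Conditions: PPh3, DIAD, THF, 0 °C to rt
Reagents that add atoms: none
Why: Intramolecular Mitsunobu etherification: the phenol is the acidic partner and displaces the activated benzylic oxygen in a 6-exo-tet SN2 closure of ring C, so C2 goes from S to R with inversion while C3 (R) is untouched, giving the 2,3-cis flavan.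

Step 13
Reactants: 20 (2R,3R)-7-(benzyloxy)-3-(methoxymethoxy)-2-[3,4,5-tris(benzyloxy)phenyl]-5-(triisopropylsilyloxy)chromane
Product: 21 (2R,3R)-7-(benzyloxy)-2-[3,4,5-tris(benzyloxy)phenyl]-5-(triisopropylsilyloxy)chroman-3-ol
Conditions: ZnBr2, n-PrSH, CH2Cl2, 0 °C to rt
Reagents that add atoms: none
Why: Lewis acid activation of the acetal with thiol capture of the methoxymethyl cation removes the MOM group quickly under conditions that should leave the aryl silyl ether, the benzyl ethers and the C2 benzylic ether intact.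

Step 14
Reactants: 22 caffeic acid
Product: 24 (E)-3-[3,4-bis(tert-butyldimethylsilyloxy)phenyl]prop-2-enoic acid, via silyl ester 23 (not isolated)
Conditions: t-BuMe2SiCl (3.3 equiv), imidazole, DMF, rt; then AcOH/THF/H2O, rt
Reagents that add atoms: tert-butyldimethylsilyl chloride CC(C)(C)[Si](C)(C)Cl
Why: Exhaustive silylation followed by selective hydrolysis of the much more labile silyl ester gives the acid with both catechol oxygens masked as fluoride-labile ethers.

Step 15
Reactants: 21 (2R,3R)-7-(benzyloxy)-2-[3,4,5-tris(benzyloxy)phenyl]-5-(triisopropylsilyloxy)chroman-3-ol; 24 (E)-3-[3,4-bis(tert-butyldimethylsilyloxy)phenyl]prop-2-enoic acid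
Product: 25 (2R,3R)-7-(benzyloxy)-2-[3,4,5-tris(benzyloxy)phenyl]-5-(triisopropylsilyloxy)chroman-3-yl (E)-3-[3,4-bis(tert-butyldimethylsilyloxy)phenyl]prop-2-enoate
Conditions: DCC, DMAP, CH2Cl2, 0 °C to rt
Reagents that add atoms: none
Why: Steglich esterification acylates the only free hydroxyl (axial C3–OH) without touching a stereocentre; no phenol is free, because the benzannulation delivered C5 as a silyl ether.

Step 16
Reactants: 25 the fully protected caffeate
Product: 26 (2R,3R)-7-(benzyloxy)-5-hydroxy-2-[3,4,5-tris(benzyloxy)phenyl]chroman-3-yl (E)-3-(3,4-dihydroxyphenyl)prop-2-enoate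
Conditions: n-Bu4NF, AcOH (1:1), THF, 0 °C
Reagents that add atoms: none
Why: Buffered fluoride cleaves the three aryl silyl ethers (two on the caffeoyl ring, one at C5) and the acetic acid buffer protects the ester and the catechol from basic conditions.

Step 17
Reactants: 26 (2R,3R)-7-(benzyloxy)-5-hydroxy-2-[3,4,5-tris(benzyloxy)phenyl]chroman-3-yl (E)-3-(3,4-dihydroxyphenyl)prop-2-enoate
Product: 27 epigallocatechin 3-O-caffeate
Conditions: BCl3, pentamethylbenzene, CH2Cl2, −78 °C; MeOH quench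
Reagents that add atoms: none
Why: BCl3 with pentamethylbenzene as a non-basic benzyl cation scavenger cleaves the four aryl benzyl ethers at low temperature without reducing the cinnamate alkene or cleaving the ester, which rules out hydrogenolysis here.

**Compound list**

1 | 3,4,5-trihydroxybenzaldehyde | O=Cc1cc(O)c(O)c(O)c1 | starting material
2 | 3,4,5-tris(benzyloxy)benzaldehyde | O=Cc1cc(OCc2ccccc2)c(OCc2ccccc2)c(OCc2ccccc2)c1 | intermediate
3 | racemic 1-[3,4,5-tris(benzyloxy)phenyl]prop-2-en-1-ol | C=CC(O)c1cc(OCc2ccccc2)c(OCc2ccccc2)c(OCc2ccccc2)c1 | intermediate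
4 | (S)-[(R)-oxiran-2-yl][3,4,5-tris(benzyloxy)phenyl]methanol | O[C@@H](c1cc(OCc2ccccc2)c(OCc2ccccc2)c(OCc2ccccc2)c1)[C@H]1CO1 | intermediate
5 | triethyl{(S)-[(R)-oxiran-2-yl][3,4,5-tris(benzyloxy)phenyl]methoxy}silane | CC[Si](CC)(CC)O[C@@H](c1cc(OCc2ccccc2)c(OCc2ccccc2)c(OCc2ccccc2)c1)[C@H]1CO1 | intermediate
6 | (1S,2R)-1-(triethylsilyloxy)-1-[3,4,5-tris(benzyloxy)phenyl]-5-(trimethylsilyl)pent-4-yn-2-ol | O[C@@H]([C@@H](O[Si](CC)(CC)CC)c1cc(OCc2ccccc2)c(OCc2ccccc2)c(OCc2ccccc2)c1)CC#C[Si](C)(C)C | intermediate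
7 | (1S,2R)-2-(methoxymethoxy)-1-(triethylsilyloxy)-1-[3,4,5-tris(benzyloxy)phenyl]-5-(trimethylsilyl)pent-4-yne | COCO[C@@H]([C@@H](O[Si](CC)(CC)CC)c1cc(OCc2ccccc2)c(OCc2ccccc2)c(OCc2ccccc2)c1)CC#C[Si](C)(C)C | intermediate
8 | (1S,2R)-2-(methoxymethoxy)-1-(triethylsilyloxy)-1-[3,4,5-tris(benzyloxy)phenyl]pent-4-yne | COCO[C@@H]([C@@H](O[Si](CC)(CC)CC)c1cc(OCc2ccccc2)c(OCc2ccccc2)c(OCc2ccccc2)c1)CC#C | intermediate
9 | lithium acetylide of 8 | COCO[C@@H]([C@@H](O[Si](CC)(CC)CC)c1cc(OCc2ccccc2)c(OCc2ccccc2)c(OCc2ccccc2)c1)CC#C[Li] | intermediate (not isolated)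
10 | lithium ynolate, lithium (4R,5S)-4-(methoxymethoxy)-5-(triethylsilyloxy)-5-[3,4,5-tris(benzyloxy)phenyl]pent-1-yn-1-olate | COCO[C@@H]([C@@H](O[Si](CC)(CC)CC)c1cc(OCc2ccccc2)c(OCc2ccccc2)c(OCc2ccccc2)c1)CC#C[O-].[Li+] | intermediate (not isolated)
11 | triisopropyl{[(4R,5S)-4-(methoxymethoxy)-5-(triethylsilyloxy)-5-[3,4,5-tris(benzyloxy)phenyl]pent-1-yn-1-yl]oxy}silane (siloxyalkyne, key-step precursor) | COCO[C@@H]([C@@H](O[Si](CC)(CC)CC)c1cc(OCc2ccccc2)c(OCc2ccccc2)c(OCc2ccccc2)c1)CC#CO[Si](C(C)C)(C(C)C)C(C)C | intermediate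
12 | 3-ethoxycyclobut-2-en-1-one | CCOC1=CC(=O)C1 | starting material
13 | 3-(benzyloxy)cyclobut-2-en-1-one (key-step precursor) | O=C1CC(OCc2ccccc2)=C1 | intermediate
14 | 3-(benzyloxy)buta-1,3-dien-1-one (vinylketene) | C=C(OCc1ccccc1)C=C=O | intermediate (not isolated)
15 | 4-[1-(benzyloxy)ethenyl]-2-alkyl-3-(triisopropylsilyloxy)cyclobut-2-en-1-one, alkyl = the (2R,3S) chain; ring sp3 carbon a diastereomer mixture | COCO[C@@H]([C@@H](O[Si](CC)(CC)CC)c1cc(OCc2ccccc2)c(OCc2ccccc2)c(OCc2ccccc2)c1)CC1=C(O[Si](C(C)C)(C(C)C)C(C)C)C(C(=C)OCc2ccccc2)C1=O | intermediate (not isolated)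
16 | dienylketene, 5-(benzyloxy)-2-alkyl-3-(triisopropylsilyloxy)hexa-1,3,5-trien-1-one, alkyl = the (2R,3S) chain | COCO[C@@H]([C@@H](O[Si](CC)(CC)CC)c1cc(OCc2ccccc2)c(OCc2ccccc2)c(OCc2ccccc2)c1)CC(=C=O)/C(O[Si](C(C)C)(C(C)C)C(C)C)=C\C(=C)OCc1ccccc1 | intermediate (not isolated)
17 | 5-(benzyloxy)-2-alkyl-3-(triisopropylsilyloxy)cyclohexa-2,4-dien-1-one, alkyl = the (2R,3S) chain | COCO[C@@H]([C@@H](O[Si](CC)(CC)CC)c1cc(OCc2ccccc2)c(OCc2ccccc2)c(OCc2ccccc2)c1)CC1=C(O[Si](C(C)C)(C(C)C)C(C)C)C=C(OCc2ccccc2)CC1=O | intermediate (not isolated)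
18 | 5-(benzyloxy)-2-{(2R,3S)-2-(methoxymethoxy)-3-(triethylsilyloxy)-3-[3,4,5-tris(benzyloxy)phenyl]propyl}-3-(triisopropylsilyloxy)phenol (key-step product) | COCO[C@@H]([C@@H](O[Si](CC)(CC)CC)c1cc(OCc2ccccc2)c(OCc2ccccc2)c(OCc2ccccc2)c1)Cc1c(O)cc(OCc2ccccc2)cc1O[Si](C(C)C)(C(C)C)C(C)C | intermediate
19 | 5-(benzyloxy)-2-{(2R,3S)-3-hydroxy-2-(methoxymethoxy)-3-[3,4,5-tris(benzyloxy)phenyl]propyl}-3-(triisopropylsilyloxy)phenol | COCO[C@@H]([C@@H](O)c1cc(OCc2ccccc2)c(OCc2ccccc2)c(OCc2ccccc2)c1)Cc1c(O)cc(OCc2ccccc2)cc1O[Si](C(C)C)(C(C)C)C(C)C | intermediate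
20 | (2R,3R)-7-(benzyloxy)-3-(methoxymethoxy)-2-[3,4,5-tris(benzyloxy)phenyl]-5-(triisopropylsilyloxy)chromane | COCO[C@@H]1Cc2c(O[Si](C(C)C)(C(C)C)C(C)C)cc(OCc3ccccc3)cc2O[C@@H]1c1cc(OCc2ccccc2)c(OCc2ccccc2)c(OCc2ccccc2)c1 | intermediate
21 | (2R,3R)-7-(benzyloxy)-2-[3,4,5-tris(benzyloxy)phenyl]-5-(triisopropylsilyloxy)chroman-3-ol | O[C@@H]1Cc2c(O[Si](C(C)C)(C(C)C)C(C)C)cc(OCc3ccccc3)cc2O[C@@H]1c1cc(OCc2ccccc2)c(OCc2ccccc2)c(OCc2ccccc2)c1 | intermediate
22 | caffeic acid | O=C(O)/C=C/c1ccc(O)c(O)c1 | starting material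
23 | tert-butyldimethylsilyl (E)-3-[3,4-bis(tert-butyldimethylsilyloxy)phenyl]prop-2-enoate | CC(C)(C)[Si](C)(C)OC(=O)/C=C/c1ccc(O[Si](C)(C)C(C)(C)C)c(O[Si](C)(C)C(C)(C)C)c1 | intermediate (not isolated)
24 | (E)-3-[3,4-bis(tert-butyldimethylsilyloxy)phenyl]prop-2-enoic acid | O=C(O)/C=C/c1ccc(O[Si](C)(C)C(C)(C)C)c(O[Si](C)(C)C(C)(C)C)c1 | intermediate
25 | (2R,3R)-7-(benzyloxy)-2-[3,4,5-tris(benzyloxy)phenyl]-5-(triisopropylsilyloxy)chroman-3-yl (E)-3-[3,4-bis(tert-butyldimethylsilyloxy)phenyl]prop-2-enoate | O=C(/C=C/c1ccc(O[Si](C)(C)C(C)(C)C)c(O[Si](C)(C)C(C)(C)C)c1)O[C@@H]1Cc2c(O[Si](C(C)C)(C(C)C)C(C)C)cc(OCc3ccccc3)cc2O[C@@H]1c1cc(OCc2ccccc2)c(OCc2ccccc2)c(OCc2ccccc2)c1 | intermediate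
26 | (2R,3R)-7-(benzyloxy)-5-hydroxy-2-[3,4,5-tris(benzyloxy)phenyl]chroman-3-yl (E)-3-(3,4-dihydroxyphenyl)prop-2-enoate | O=C(/C=C/c1ccc(O)c(O)c1)O[C@@H]1Cc2c(O)cc(OCc3ccccc3)cc2O[C@@H]1c1cc(OCc2ccccc2)c(OCc2ccccc2)c(OCc2ccccc2)c1 | intermediate
27 | epigallocatechin 3-O-caffeate, (2R,3R) | O=C(/C=C/c1ccc(O)c(O)c1)O[C@@H]1Cc2c(O)cc(O)cc2O[C@@H]1c1cc(O)c(O)c(O)c1 | target

**Step count and risk**

Total steps: 17. Longest linear sequence: 15 (steps 1–8, 10–13, 15–17); steps 9 and 14 make the two side partners.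

Steps most likely to fail:

1. Step 10 (benzannulation). The donor-substituted cyclobutenone may open too slowly, so that oligomerisation of the vinylketene, acylation of the new phenol by vinylketene, or thermal decay of the siloxyalkyne outruns the [2+2] capture. The fallback sets out from siloxyalkyne 11 and returns at phenol 18; it makes the same vinylketene 14 without any thermal ring opening. Trimethylphosphine-catalysed conjugate addition of benzyl alcohol to ethyl but-2-ynoate in CH2Cl2 should give ethyl (E)-3-(benzyloxy)but-2-enoate F1. Saponification (LiOH, THF/H2O, buffered acidification in the cold) gives (E)-3-(benzyloxy)but-2-enoic acid F2, and oxalyl chloride with catalytic DMF gives (E)-3-(benzyloxy)but-2-enoyl chloride F3. Slow addition of Et3N to F3 and 11 in toluene at 0 °C to rt brings about 1,4-dehydrochlorination to 14, which is captured as vinylcyclobutenone 15. After filtration of the ammonium salt the solution is warmed to 80 °C to carry 15 through 16 and 17 to 18.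

2. Step 12 (Mitsunobu closure of ring C). At the hindered, electron-rich benzylic centre the activated oxygen may leave by ionisation or β-elimination, or be intercepted by the reduced azo reagent, so that inversion at C2 is incomplete or the ring does not close. The fallback sets out from 19 and returns at 21; it uses an internal leaving group in place of the phosphonium. The MOM group is removed first (ZnBr2, n-PrSH, CH2Cl2) to give 5-(benzyloxy)-2-{(2R,3S)-2,3-dihydroxy-3-[3,4,5-tris(benzyloxy)phenyl]propyl}-3-(triisopropylsilyloxy)phenol F4. Triethyl orthoformate with pyridinium p-toluenesulfonate in 1,2-dichloroethane converts the anti diol into the cyclic 2-ethoxy-1,3-dioxolane F5. On warming to 60 °C this ionises to the dioxolanylium ion, which the phenol opens at the benzylic carbon with inversion to give the 2,3-cis (2R,3R)-flavan-3-yl formate F6. Mild methanolysis (KHCO3, MeOH, 0 °C) then gives 21.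

3. Step 3 (kinetic resolution). The rate difference between the enantiomers of a terminal vinyl carbinol may be too small, or the titanium alkoxide may open the terminal epoxide, so that the epoxy alcohol is obtained with eroded enantiomeric purity. The fallback sets out from racemate 3 and returns at 4; it separates the resolution from the epoxidation. Acylation with vinyl acetate and Candida antarctica lipase B in tert-butyl methyl ether should acetylate the (R)-enantiomer (aryl as the large, vinyl as the medium substituent) to give (R)-1-[3,4,5-tris(benzyloxy)phenyl]prop-2-en-1-yl acetate F7, which is separated from the unreacted (S)-alcohol. Methanolysis (K2CO3, MeOH) gives (R)-1-[3,4,5-tris(benzyloxy)phenyl]prop-2-en-1-ol F8. Sharpless epoxidation of F8 with Ti(OiPr)4, L-(+)-diisopropyl tartrate and t-BuOOH, now the matched pairing and run to full conversion, gives 4.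

**Further compounds**

F1 | step 10 | ethyl (E)-3-(benzyloxy)but-2-enoate | CCOC(=O)/C=C(\C)OCc1ccccc1
F2 | step 10 | (E)-3-(benzyloxy)but-2-enoic acid | OC(=O)/C=C(\C)OCc1ccccc1
F3 | step 10 | (E)-3-(benzyloxy)but-2-enoyl chloride | ClC(=O)/C=C(\C)OCc1ccccc1
F4 | step 12 | 5-(benzyloxy)-2-{(2R,3S)-2,3-dihydroxy-3-[3,4,5-tris(benzyloxy)phenyl]propyl}-3-(triisopropylsilyloxy)phenol | O[C@@H]([C@@H](O)c1cc(OCc2ccccc2)c(OCc2ccccc2)c(OCc2ccccc2)c1)Cc1c(O)cc(OCc2ccccc2)cc1O[Si](C(C)C)(C(C)C)C(C)C
F5 | step 12 | cyclic orthoformate, 5-(benzyloxy)-2-{[(4R,5S)-2-ethoxy-5-[3,4,5-tris(benzyloxy)phenyl]-1,3-dioxolan-4-yl]methyl}-3-(triisopropylsilyloxy)phenol | CCOC1O[C@@H]([C@@H](O1)c1cc(OCc2ccccc2)c(OCc2ccccc2)c(OCc2ccccc2)c1)Cc1c(O)cc(OCc2ccccc2)cc1O[Si](C(C)C)(C(C)C)C(C)C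
F6 | step 12 | (2R,3R)-7-(benzyloxy)-2-[3,4,5-tris(benzyloxy)phenyl]-5-(triisopropylsilyloxy)chroman-3-yl formate | O=CO[C@@H]1Cc2c(O[Si](C(C)C)(C(C)C)C(C)C)cc(OCc3ccccc3)cc2O[C@@H]1c1cc(OCc2ccccc2)c(OCc2ccccc2)c(OCc2ccccc2)c1
F7 | step 3 | (R)-1-[3,4,5-tris(benzyloxy)phenyl]prop-2-en-1-yl acetate | C=C[C@@H](OC(C)=O)c1cc(OCc2ccccc2)c(OCc2ccccc2)c(OCc2ccccc2)c1
F8 | step 3 | (R)-1-[3,4,5-tris(benzyloxy)phenyl]prop-2-en-1-ol | C=C[C@@H](O)c1cc(OCc2ccccc2)c(OCc2ccccc2)c(OCc2ccccc2)c1
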